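**Assumption:** the target has no stereocentre and is achiral, so no enantiocontrol is needed; the carbinol centres that appear in intermediates are racemic and are erased in step 5. Ring letters: ring A = 4‑hydroxy‑3‑aryloxyphenyl, ring B = meta‑phenylene, ring C = the trioxygenated ring, ring D = para‑phenylene.

**Retrosynthetic overview**
1. Target ⇐ tri‑O‑methyl macrocycle (BBr3) ⇐ macrocyclic acyloin, by hydrogenolysis of every benzylic C–O bond.
2. Key disconnection: the A–D CH2–CH2 bridge, cut between two aldehyde carbons. Forward, an N‑heterocyclic carbene turns one aldehyde into an acyl anion equivalent (Breslow enaminol) that attacks the other aldehyde and closes the macrocycle.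
3. Open‑chain dialdehyde ⇐ Ullmann ether (ring A–O–ring B, isovanillin) and SNAr ether (ring C–O–ring D, 4‑fluorobenzaldehyde).
4. B–C bridge ⇐ benzylic zinc addition of a 3‑bromobenzyl unit to 3‑hydroxy‑4,5‑dimethoxybenzaldehyde; its carbinol oxygen is carried along and removed together with the acyloin oxygens.
5. Ring order: the four benzene rings are bought; the only ring formed is the 19‑membered macrocycle, in step 4.

**Route**

Step 1
Reactants: 1 3‑bromobenzyl bromide; 2 3‑hydroxy‑4,5‑dimethoxybenzaldehyde
Product: 4 rac‑5‑[2‑(3‑bromophenyl)‑1‑hydroxyethyl]‑2,3‑dimethoxyphenol, via 3‑bromobenzylzinc bromide 3 (not isolated)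
Conditions: 1 (2.5 equiv), Zn dust, LiCl, THF, 0 to 25 °C; then 2, THF, 0 to 25 °C; aq NH4Cl work‑up
Reagents that add atoms: none
Why: Zinc inserts only into the benzylic C–Br bond (the aryl C–Br bond is inert to Zn/LiCl at 25 °C) and the benzylic zinc reagent adds 1,2 to the aldehyde (Knochel‑type insertion and addition); one equivalent of 3 is sacrificed to the phenol, and the new carbinol centre is racemic and removed in step 5.

Step 2
Reactants: 4 rac‑5‑[2‑(3‑bromophenyl)‑1‑hydroxyethyl]‑2,3‑dimethoxyphenol; 5 4‑fluorobenzaldehyde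
Product: 6 rac‑4‑{5‑[2‑(3‑bromophenyl)‑1‑hydroxyethyl]‑2,3‑dimethoxyphenoxy}benzaldehyde
Conditions: K2CO3, DMF, 110 °C
Reagents that add atoms: none
Why: Nucleophilic aromatic substitution (SNAr): the phenoxide displaces fluoride para to the formyl group, while the secondary alcohol is not deprotonated by K2CO3 and the aryl bromide is inert; no new stereocentre.

Step 3
Reactants: 6 rac‑4‑{5‑[2‑(3‑bromophenyl)‑1‑hydroxyethyl]‑2,3‑dimethoxyphenoxy}benzaldehyde; 7 isovanillin (3‑hydroxy‑4‑methoxybenzaldehyde)
Product: 8 rac‑3‑(3‑{2‑[3‑(4‑formylphenoxy)‑4,5‑dimethoxyphenyl]‑2‑hydroxyethyl}phenoxy)‑4‑methoxybenzaldehyde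
Conditions: CuI (10 mol%), N,N‑dimethylglycine hydrochloride (30 mol%), Cs2CO3, 1,4‑dioxane, 100 °C
Reagents that add atoms: none
Why: Ligand‑accelerated Ullmann diaryl ether coupling of the isovanillin phenoxide with the unactivated aryl bromide; non‑enolisable aldehydes and the secondary alcohol tolerate these conditions, and no new stereocentre forms.

Step 4
Reactants: 8 rac‑3‑(3‑{2‑[3‑(4‑formylphenoxy)‑4,5‑dimethoxyphenyl]‑2‑hydroxyethyl}phenoxy)‑4‑methoxybenzaldehyde
Product: 10 macrocyclic acyloin (ring D–C(=O)–CH(OH)–ring A; diastereomer mixture; racemic), via Breslow enaminol 9 (not isolated)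
Conditions: 2‑(pentafluorophenyl)‑6,7‑dihydro‑5H‑pyrrolo[2,1‑c][1,2,4]triazol‑2‑ium tetrafluoroborate (20 mol%), DBU (20 mol%), degassed THF, 2 mM, syringe‑pump addition, 45 °C, Ar
Reagents that add atoms: none
Why: Proposed new method: the triazolylidene adds to one formyl group and proton transfer gives enaminol 9, an acyl anion equivalent whose carbon attacks the second, normally equally electrophilic, formyl carbon to close the 19‑membered ring; benzoin formation is reversible, so open oligomers can revert and funnel to the cyclic monomer at high dilution, and whichever aldehyde becomes the acyl anion the same C–C bond results and both oxygens are removed in step 5; the new carbinol centre is uncontrolled; closest known chemistry is the carbene‑catalysed intramolecular crossed benzoin to 5‑ to 7‑membered rings and the intermolecular benzoin condensation of alkoxybenzaldehydes with triazolylidene catalysts.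

Step 5
Reactants: 10 macrocyclic acyloin
Product: 11 tri‑O‑methyl ether of the target (A–D and B–C bridges both CH2–CH2)
Conditions: H2 (4 atm), Pd/C (10 wt% Pd), AcOH/EtOAc, HClO4 (cat.), 40 °C
Reagents that add atoms: none
Why: Acid‑promoted benzylic hydrogenolysis over palladium reduces the aryl ketone to the carbinol and cleaves all three benzylic C–O bonds (each on a carbon next to an oxygenated arene) to CH2, which erases every stereocentre; diaryl and methyl ethers survive.

Step 6
Reactants: 11 tri‑O‑methyl ether of the target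
Product: 12 target (CNP0495401.0)
Conditions: BBr3 (8 equiv), CH2Cl2, −78 to 0 °C; then MeOH, H2O (under Ar)
Reagents that add atoms: none
Why: BBr3 demethylation of the three aryl methyl ethers (bromide attacks the methyl carbon of the boron‑complexed ether); the diaryl ether bonds have no sp3 carbon and are untouched; no stereocentre is involved.

**Compound list**
1 | 3‑bromobenzyl bromide | BrCc1cccc(Br)c1 | starting material
2 | 3‑hydroxy‑4,5‑dimethoxybenzaldehyde | O=Cc1cc(O)c(OC)c(OC)c1 | starting material
3 | 3‑bromobenzylzinc bromide | Br[Zn]Cc1cccc(Br)c1 | intermediate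
4 | rac‑5‑[2‑(3‑bromophenyl)‑1‑hydroxyethyl]‑2,3‑dimethoxyphenol | OC(Cc1cccc(Br)c1)c1cc(O)c(OC)c(OC)c1 | intermediate
5 | 4‑fluorobenzaldehyde | O=Cc1ccc(F)cc1 | starting material
6 | rac‑4‑{5‑[2‑(3‑bromophenyl)‑1‑hydroxyethyl]‑2,3‑dimethoxyphenoxy}benzaldehyde | O=Cc1ccc(Oc2cc(C(O)Cc3cccc(Br)c3)cc(OC)c2OC)cc1 | intermediate
7 | isovanillin (3‑hydroxy‑4‑methoxybenzaldehyde) | O=Cc1ccc(OC)c(O)c1 | starting material
8 | rac‑3‑(3‑{2‑[3‑(4‑formylphenoxy)‑4,5‑dimethoxyphenyl]‑2‑hydroxyethyl}phenoxy)‑4‑methoxybenzaldehyde | O=Cc1ccc(OC)c(Oc2cccc(CC(O)c3cc(OC)c(OC)c(Oc4ccc(C=O)cc4)c3)c2)c1 | intermediate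
9 | Breslow enaminol of 8 (carbene adduct at the ring D formyl carbon; ring A aldehyde still free) | O=Cc1ccc(OC)c(Oc2cccc(CC(O)c3cc(OC)c(OC)c(Oc4ccc(C(O)=C5N(c6c(F)c(F)c(F)c(F)c6F)N=C6CCCN56)cc4)c3)c2)c1 | intermediate
10 | macrocyclic acyloin: 19‑membered ring; C=O on the bridge carbon at ring D; CH(OH) on the bridge carbon at ring A; CH(OH) on the bridge carbon at ring C; OMe on ring A and two OMe on ring C; diastereomer mixture, each racemic | COc1ccc2cc1Oc1cccc(c1)CC(O)c1cc(OC)c(OC)c(c1)Oc1ccc(cc1)C(=O)C2O | intermediate
11 | tri‑O‑methyl ether of the target (OMe on ring A and two OMe on ring C in place of the three OH) | COc1ccc2cc1Oc1cccc(c1)CCc1cc(OC)c(OC)c(c1)Oc1ccc(cc1)CC2 | intermediate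
12 | CNP0495401.0 (achiral) | Oc1ccc2cc1Oc1cccc(c1)CCc1cc(O)c(O)c(c1)Oc1ccc(cc1)CC2 | target

**Totals**
Total step count: 6. Longest linear sequence: 6 steps (1/2 → 12).

**Three steps most likely to fail, with fallbacks**

Step 4 (carbene macrocyclisation): two para‑alkoxy aldehydes are slow benzoin partners and the ring has 19 members, so conversion or the monomer/oligomer balance may be poor. The fallback sets out from 8 and comes back at 11. Slow addition of 8 to SmI2 in THF at 25 °C (2 mM) couples the two formyl carbons irreversibly through ketyl radical anions (intramolecular pinacol coupling) to give the macrocyclic triol F1, a diastereomer mixture with a 1,2‑diol on the A–D bridge. F1 is hydrogenolysed under the step 5 conditions to 11.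

Step 5 (triple benzylic hydrogenolysis): under acid the diol stage of the acyloin may undergo pinacol‑type aryl migration, or the reaction may stall at a ketone or carbinol. The fallback sets out from 10 and comes back at 11 without hydrogenation. TMSCl/NaI in MeCN at 25 °C replaces both hydroxyl groups by iodide and reduces the iodides with the HI formed, giving the macrocyclic ketone F2 (ring D–C(=O)–CH2–ring A, B–C bridge already CH2–CH2). Et3SiH/TFA in CH2Cl2 then reduces this electron‑rich aryl ketone to CH2 by ionic hydrogenation, giving 11.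

Step 3 (Ullmann coupling): the ortho‑methoxy phenol of isovanillin is hindered and the aryl bromide is unactivated, with two aldehydes present. The fallback sets out from 6 and comes back at 8 with the coupling polarity changed. Miyaura borylation of 6 (B2pin2, Pd(dppf)Cl2, KOAc, dioxane, 85 °C) gives the pinacol boronate F3. Oxidative Chan–Lam coupling of F3 with 7 (Cu(OAc)2, pyridine, B(OH)3, MeCN, air, 70 °C) gives 8.

**Further compounds**
F1 | step 4 | macrocyclic triol (A–D bridge CH(OH)–CH(OH); ring C side carbinol kept; tri‑O‑methyl; diastereomer mixture, racemic) | COc1ccc2cc1Oc1cccc(c1)CC(O)c1cc(OC)c(OC)c(c1)Oc1ccc(cc1)C(O)C2O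
F2 | step 5 | macrocyclic ketone (ring D–C(=O)–CH2–ring A; B–C bridge CH2–CH2; tri‑O‑methyl) | COc1ccc2cc1Oc1cccc(c1)CCc1cc(OC)c(OC)c(c1)Oc1ccc(cc1)C(=O)C2
F3 | step 3 | rac‑4‑{5‑[1‑hydroxy‑2‑(3‑(4,4,5,5‑tetramethyl‑1,3,2‑dioxaborolan‑2‑yl)phenyl)ethyl]‑2,3‑dimethoxyphenoxy}benzaldehyde | O=Cc1ccc(Oc2cc(C(O)Cc3cccc(B4OC(C)(C)C(C)(C)O4)c3)cc(OC)c2OC)cc1
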